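**Retrosynthetic overview**
- The target comes from its C8 ketone by α-face methyl addition; that ketone comes from a 9α-hydroxy-8-keto butenolide by the key O–C13 bond formation (5-exo oxa-Michael), which closes the spiro-tetrahydrofuran and sets C13.
- The α-ketol comes from a C8=C9 alkene by α-face ketohydroxylation (C9–O); the side chain comes from an enol triflate, a vinylstannane and 4-bromofuran-2(5H)-one (Stille, then B-alkyl Suzuki).
- The tricyclic keto-lactone comes from a Δ5(6) tert-butyl ester by bromolactonisation (C6–O bond, γ-lactone) and radical debromination (5α-H).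
- The bicyclic ester comes from 2-methylcyclohexane-1,3-dione, acrolein and an α-methyl ylide by Michael addition, Wittig olefination, desymmetrising copper hydride reductive aldol (ring A, C4, C10) and dehydration.
- Ring order: B (bought) → A → γ-lactone → butenolide (bought, coupled) → spiro-tetrahydrofuran.

Assumption and notation: labdane numbering is used in names and explanations (C19 = lactone carbonyl on C4, C18 = 4α-methyl, C20 = 10-methyl, C17 = 8-methyl, side chain C11–C16); 4-bromofuran-2(5H)-one and tributyl(vinyl)stannane are taken as purchased.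

**Step 1**
Reactants: 1 2-methylcyclohexane-1,3-dione; 2 acrolein
Product: 3 3-(1-methyl-2,6-dioxocyclohexyl)propanal
Conditions: acrolein (1.5 equiv), H2O, rt, 16 h
Reagents that add atoms: none
Why: Michael addition of the acidic cyclic 1,3-dione to acrolein quaternises the future C10 cleanly; no stereocentre arises because the dione is symmetric.

**Step 2**
Reactants: 4 tert-butyl 2-bromopropanoate; 5 triphenylphosphine
Product: 7 tert-butyl 2-(triphenyl-λ5-phosphanylidene)propanoate, via phosphonium bromide 6 (not isolated)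
Conditions: toluene, 80 °C; then aq. NaOH, CH2Cl2, rt
Reagents that add atoms: none
Why: SN2 quaternisation of PPh3 by the α-bromo ester and deprotonation of the salt is the standard preparation of a stabilised Wittig ylide.

**Step 3**
Reactants: 3 3-(1-methyl-2,6-dioxocyclohexyl)propanal; 7 tert-butyl 2-(triphenyl-λ5-phosphanylidene)propanoate
Product: 8 tert-butyl (2E)-2-methyl-5-(1-methyl-2,6-dioxocyclohexyl)pent-2-enoate
Conditions: CH2Cl2, rt → 40 °C, 12 h
Reagents that add atoms: none
Why: Wittig olefination with a stabilised α-methyl ylide is aldehyde-selective (the hindered ring ketones do not react) and E-selective.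

**Step 4**
Reactants: 8 tert-butyl (2E)-2-methyl-5-(1-methyl-2,6-dioxocyclohexyl)pent-2-enoate
Product: 10 tert-butyl (1S,4aS,8aR)-8a-hydroxy-1,4a-dimethyl-5-oxodecahydronaphthalene-1-carboxylate, via phenylsilyl ether 9 (not isolated)
Conditions: Cu(OAc)2·H2O (5 mol %), DTBM-SEGPHOS (5.5 mol %; the enantiomer that furnishes (1S,4aS,8aR)-10 in the screen), PhSiH3 (1.2 equiv), toluene, −30 °C → rt; then 1 M aq. HCl, THF
Reagents that add atoms: none
Why: copper hydride-catalysed desymmetrising reductive aldol cyclisation (conjugate reduction, then intramolecular aldol), in which hydride adds to C3 and the chiral copper enolate attacks one enantiotopic ring carbonyl through a chelated chair transition state, so that C10 (S) is set by catalyst control and the 4-ester and 5-OH come out cis to the angular methyl (C4 S, C5 R).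

**Step 5**
Reactants: 10 tert-butyl (1S,4aS,8aR)-8a-hydroxy-1,4a-dimethyl-5-oxodecahydronaphthalene-1-carboxylate
Product: 11 tert-butyl (1S,4aS)-1,4a-dimethyl-5-oxo-1,2,3,4,4a,5,6,7-octahydronaphthalene-1-carboxylate
Conditions: SOCl2 (1.5 equiv), pyridine, CH2Cl2, −10 → 0 °C
Reagents that add atoms: none
Why: E2 dehydration of the tertiary β-hydroxy ester through its chlorosulfite can only give the Δ5(6) alkene because C4 and C10 are quaternary; the C5 stereocentre is removed and C4 and C10 are untouched.

**Step 6**
Reactants: 11 tert-butyl (1S,4aS)-1,4a-dimethyl-5-oxo-1,2,3,4,4a,5,6,7-octahydronaphthalene-1-carboxylate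
Product: 12 (4R,5S,6R,10R)-5-bromo-9-oxo-11,12,13,14,15,16,17-heptanorlabdan-19,6-olide
Conditions: NBS (1.1 equiv), CH2Cl2, 0 °C → rt, dark
Reagents that add atoms: N-bromosuccinimide, O=C1CCC(=O)N1Br
Why: bromolactonisation, in which the bromonium ion forms on the open α-face and the axial 4β-ester carbonyl opens it trans-diaxially at C6 from the β-face (as in 5α-bromo-6β-oxy steroid chemistry) with loss of the tert-butyl group as isobutene; this forms the C6–O bond and the γ-lactone and sets C6 (β-oxygen).

**Step 7**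
Reactants: 12 (4R,5S,6R,10R)-5-bromo-9-oxo-11,12,13,14,15,16,17-heptanorlabdan-19,6-olide
Product: 13 (4S,5R,6R,10S)-9-oxo-11,12,13,14,15,16,17-heptanorlabdan-19,6-olide
Conditions: Bu3SnH (1.3 equiv), AIBN (cat.), toluene, 80 °C
Reagents that add atoms: none
Why: radical dehalogenation, in which the tertiary C5 radical takes hydrogen from the α-face because the β-face is capped by the cis-fused lactone and the 10β-methyl, giving the trans-decalin (5α-H).

**Step 8**
Reactants: 13 (4S,5R,6R,10S)-9-oxo-11,12,13,14,15,16,17-heptanorlabdan-19,6-olide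
Product: 15 (4S,5R,6R,10S)-9-(trifluoromethanesulfonyloxy)-11,12,13,14,15,16,17-heptanorlabd-8-en-19,6-olide, via potassium enolate 14 (not isolated)
Conditions: KN(SiMe3)2 (1.2 equiv), THF, −78 °C; then PhNTf2 (1.3 equiv), −78 → 0 °C; 0.5 M aq. HCl work-up
Reagents that add atoms: N-phenylbis(trifluoromethanesulfonimide), O=S(=O)(N(c1ccccc1)S(=O)(=O)C(F)(F)F)C(F)(F)F
Why: enolate O-triflation gives a single enol triflate because the ketone can enolise only towards C8 (C10 is quaternary and the lactone has no α-hydrogen).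

**Step 9**
Reactants: 15 (4S,5R,6R,10S)-9-(trifluoromethanesulfonyloxy)-11,12,13,14,15,16,17-heptanorlabd-8-en-19,6-olide; 16 tributyl(vinyl)stannane
Product: 17 (4S,5R,6R,10S)-13,14,15,16,17-pentanorlabda-8,11-dien-19,6-olide
Conditions: Pd(PPh3)4 (5 mol %), LiCl (3 equiv), THF, 65 °C
Reagents that add atoms: none
Why: Stille coupling (zerovalent palladium, LiCl-promoted) of a hindered enol triflate with a vinylstannane installs C11 and C12 without touching any stereocentre.

**Step 10**
Reactants: 17 (4S,5R,6R,10S)-13,14,15,16,17-pentanorlabda-8,11-dien-19,6-olide; 18 4-bromofuran-2(5H)-one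
Product: 20 (4S,5R,6R,10S)-17-norlabda-8,13-diene-19,6:15,16-diolide, via alkylborane 19 (not isolated)
Conditions: 9-BBN (1.2 equiv), THF, 0 °C → rt; then 18, PdCl2(dppf) (5 mol %; dppf = 1,1'-bis(diphenylphosphino)ferrocene), 3 M aq. K3PO4, DMF, rt → 40 °C
Reagents that add atoms: none
Why: 9-BBN hydroborates only the terminal vinyl group (boron on C12) and the B-alkyl Suzuki–Miyaura coupling with the β-bromobutenolide forms C12–C13, bringing in the complete butenolide ring.

**Step 11**
Reactants: 20 (4S,5R,6R,10S)-17-norlabda-8,13-diene-19,6:15,16-diolide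
Product: 21 (4S,5R,6R,9S,10S)-9-hydroxy-8-oxo-17-norlabd-13-ene-19,6:15,16-diolide
Conditions: RuCl3·xH2O (1 mol %), KHSO5 (as 2KHSO5·KHSO4·K2SO4, 5 equiv), NaHCO3 (2.5 equiv), EtOAc/MeCN/H2O 6:6:1, rt, 15 min
Reagents that add atoms: potassium peroxymonosulfate, [K+].[O-]S(=O)(=O)OO
Why: RuO4-catalysed ketohydroxylation, in which RuO4 adds to the electron-rich trisubstituted ring alkene from the α-face (anti to the 10β-methyl) and the secondary ruthenate carbon is oxidised on to the ketone, giving the 9α-hydroxy-8-ketone and setting C9 (oxygen α, chain β) while the electron-poor butenolide alkene reacts more slowly.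

**Step 12**
Reactants: 21 (4S,5R,6R,9S,10S)-9-hydroxy-8-oxo-17-norlabd-13-ene-19,6:15,16-diolide
Product: 22 (4S,5R,6R,9S,10S,13S)-9,13-epoxy-8-oxo-17-norlabdane-19,6:15,16-diolide
Conditions: chiral bifunctional iminophosphorane–thiourea organocatalyst (tert-leucine-derived azide + P(4-MeOC6H4)3, 10 mol %; antipode chosen by screening), toluene, −20 °C
Reagents that add atoms: none
Why: Proposed new method: a catalyst-controlled, spirocyclising 5-exo-trig oxa-Michael addition of a tertiary α-ketol to a β-substituted butenolide, in which the iminophosphorane (a strong, non-nucleophilic Brønsted base) reversibly deprotonates the acidified 9α-OH while the thiourea N–H donors bind the butenolide carbonyl, so that the ion-paired alkoxide is delivered to one π-face of C13 and the lactone enolate is protonated at C14 by the iminophosphoranium; at −20 °C the addition is kinetically controlled, which overrides the negligible substrate bias, sets C13 (S) and closes the tetrahydrofuran through the new O–C13 bond; the closest known reaction type is the bifunctional iminophosphorane-catalysed enantioselective intramolecular oxa-Michael addition of alcohols to α,β-unsaturated esters and amides, alongside base-mediated 9-OH to C13 closures of labdane butenolides that give epimer mixtures.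

**Step 13**
Reactants: 22 (4S,5R,6R,9S,10S,13S)-9,13-epoxy-8-oxo-17-norlabdane-19,6:15,16-diolide
Product: 23 (4S,5R,6R,8S,9S,10S,13S)-9,13-epoxy-8-hydroxylabdane-19,6:15,16-diolide
Conditions: MeLi (1.5 equiv), anhydrous CeCl3 (1.6 equiv), THF, −78 °C; then aq. NH4Cl
Reagents that add atoms: methyllithium, [Li]C
Why: organocerium 1,2-addition to the ketone occurs by equatorial attack on the α-face because the axial β trajectory is blocked by the syn-axial 10β-methyl and 6β-oxygen, giving 8α-methyl and 8β-OH (C8 S), and the weakly basic, ketone-selective trivalent cerium reagent leaves both lactones and C13 untouched.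

**Compound list**
1 | 2-methylcyclohexane-1,3-dione | CC1C(=O)CCCC1=O | starting material
2 | acrolein (prop-2-enal) | C=CC=O | starting material
3 | 3-(1-methyl-2,6-dioxocyclohexyl)propanal | CC1(CCC=O)C(=O)CCCC1=O | intermediate
4 | tert-butyl 2-bromopropanoate (racemic) | CC(Br)C(=O)OC(C)(C)C | starting material
5 | triphenylphosphine | c1ccc(cc1)P(c1ccccc1)c1ccccc1 | starting material
6 | (1-tert-butoxy-1-oxopropan-2-yl)triphenylphosphonium bromide | CC(C(=O)OC(C)(C)C)[P+](c1ccccc1)(c1ccccc1)c1ccccc1.[Br-] | intermediate (not isolated)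
7 | tert-butyl 2-(triphenyl-λ5-phosphanylidene)propanoate | CC(C(=O)OC(C)(C)C)=P(c1ccccc1)(c1ccccc1)c1ccccc1 | intermediate
8 | tert-butyl (2E)-2-methyl-5-(1-methyl-2,6-dioxocyclohexyl)pent-2-enoate | CC(C)(C)OC(=O)/C(C)=C/CCC1(C)C(=O)CCCC1=O | intermediate
9 | tert-butyl (1S,4aS,8aR)-1,4a-dimethyl-5-oxo-8a-(phenylsilyloxy)decahydronaphthalene-1-carboxylate | CC(C)(C)OC(=O)[C@@]1(C)CCC[C@]2(C)C(=O)CCC[C@]12O[SiH2]c1ccccc1 | intermediate (not isolated)
10 | tert-butyl (1S,4aS,8aR)-8a-hydroxy-1,4a-dimethyl-5-oxodecahydronaphthalene-1-carboxylate | CC(C)(C)OC(=O)[C@@]1(C)CCC[C@]2(C)C(=O)CCC[C@]12O | intermediate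
11 | tert-butyl (1S,4aS)-1,4a-dimethyl-5-oxo-1,2,3,4,4a,5,6,7-octahydronaphthalene-1-carboxylate | CC(C)(C)OC(=O)[C@@]1(C)CCC[C@]2(C)C(=O)CCC=C12 | intermediate
12 | (4R,5S,6R,10R)-5-bromo-9-oxo-11,12,13,14,15,16,17-heptanorlabdan-19,6-olide (5α-bromo; 6β-oxygen) | C1C[C@H]2OC(=O)[C@@]3(C)CCC[C@@](C)([C@@]23Br)C1=O | intermediate
13 | (4S,5R,6R,10S)-9-oxo-11,12,13,14,15,16,17-heptanorlabdan-19,6-olide (5α-H; 6β-oxygen) | C1C[C@H]2OC(=O)[C@@]3(C)CCC[C@@](C)([C@@H]23)C1=O | intermediate
14 | potassium 8-en-9-olate of 13 | [K+].[O-]C1=CC[C@H]2OC(=O)[C@@]3(C)CCC[C@@]1(C)[C@@H]23 | intermediate (not isolated)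
15 | (4S,5R,6R,10S)-9-(trifluoromethanesulfonyloxy)-11,12,13,14,15,16,17-heptanorlabd-8-en-19,6-olide | FC(F)(F)S(=O)(=O)OC1=CC[C@H]2OC(=O)[C@@]3(C)CCC[C@@]1(C)[C@@H]23 | intermediate
16 | tributyl(vinyl)stannane | C=C[Sn](CCCC)(CCCC)CCCC | starting material
17 | (4S,5R,6R,10S)-13,14,15,16,17-pentanorlabda-8,11-dien-19,6-olide | C=CC1=CC[C@H]2OC(=O)[C@@]3(C)CCC[C@@]1(C)[C@@H]23 | intermediate
18 | 4-bromofuran-2(5H)-one | BrC1=CC(=O)OC1 | starting material
19 | (4S,5R,6R,10S)-12-(9-borabicyclo[3.3.1]nonan-9-yl)-13,14,15,16,17-pentanorlabd-8-en-19,6-olide | C(CB1C2CCCC1CCC2)C1=CC[C@H]2OC(=O)[C@@]3(C)CCC[C@@]1(C)[C@@H]23 | intermediate (not isolated)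
20 | (4S,5R,6R,10S)-17-norlabda-8,13-diene-19,6:15,16-diolide | O=C1OCC(CCC2=CC[C@H]3OC(=O)[C@@]4(C)CCC[C@@]2(C)[C@@H]34)=C1 | intermediate
21 | (4S,5R,6R,9S,10S)-9-hydroxy-8-oxo-17-norlabd-13-ene-19,6:15,16-diolide (9α-OH) | O=C1OCC(CC[C@@]2(O)C(=O)C[C@H]3OC(=O)[C@@]4(C)CCC[C@@]2(C)[C@@H]34)=C1 | intermediate
22 | (4S,5R,6R,9S,10S,13S)-9,13-epoxy-8-oxo-17-norlabdane-19,6:15,16-diolide | O=C1C[C@H]2OC(=O)[C@@]3(C)CCC[C@@](C)([C@@H]23)[C@@]12CC[C@]1(COC(=O)C1)O2 | intermediate
23 | (4S,5R,6R,8S,9S,10S,13S)-9,13-epoxy-8-hydroxylabdane-19,6:15,16-diolide (8β-OH; 9α-oxygen) | C[C@]1(O)C[C@H]2OC(=O)[C@@]3(C)CCC[C@@](C)([C@@H]23)[C@@]12CC[C@]1(COC(=O)C1)O2 | target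

**Totals**
Total step count: 13.
Longest linear sequence: 12 steps (steps 1 and 3–13, from 2-methylcyclohexane-1,3-dione).

**The three steps most likely to fail, with fallbacks**

Step 4 (desymmetrising reductive aldol; the enolate is fully substituted, so reactivity, ee and dr are not assured). The fallback sets out from 8 and comes back at 10. The enantio-determining event is moved to a Corey–Bakshi–Shibata reduction: (S)-2-methyl-CBS-oxazaborolidine with catecholborane in toluene at −78 °C reduces one ring carbonyl and gives tert-butyl (2E)-5-[(1R,2R)-2-hydroxy-1-methyl-6-oxocyclohexyl]-2-methylpent-2-enoate F1, the minor diastereomer being removed by chromatography. Ring A is then closed under substrate control with stoichiometric [(Ph3P)CuH]6 in toluene (conjugate reduction, then aldol onto the remaining ketone) to give tert-butyl (1S,4aR,5R,8aR)-5,8a-dihydroxy-1,4a-dimethyldecahydronaphthalene-1-carboxylate F2. Dess–Martin oxidation of the secondary alcohol of F2 returns 10. This fallback addresses poor enantiocontrol; it does not help if the quaternary centre cannot be formed by reductive aldol at all.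

Step 11 (one-pot ketohydroxylation; risk of attack on the butenolide alkene or over-oxidation). The fallback sets out from 20 and comes back at 21. OsO4 (2 mol %) with N-methylmorpholine N-oxide in acetone/H2O at 0 °C dihydroxylates the ring alkene from the α-face and gives (4S,5R,6R,8R,9S,10S)-8,9-dihydroxy-17-norlabd-13-ene-19,6:15,16-diolide F3. Dess–Martin periodinane then oxidises only the secondary 8-OH and gives 21.

Step 12 (the proposed new method; the catalyst may not override the substrate or may not turn over with a tertiary α-ketol). The fallback uses known chemistry, sets out from 21 and comes back at 22. Stereocontrol by a chiral catalyst is given up in favour of thermodynamic closure, separation and recycling: DBU (0.2 equiv) in CH2Cl2 at rt effects the known base-mediated, reversible 9-OH to C13 oxa-Michael closure and gives 22 together with its C13 epimer (4S,5R,6R,9S,10S,13R)-9,13-epoxy-8-oxo-17-norlabdane-19,6:15,16-diolide F4. Compound 22 is separated by chromatography, and F4 is re-exposed to DBU, which re-opens it by retro-oxa-Michael reaction and re-closes it, so material is funnelled to 22 over recycles.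

**Further compounds**
F1 | step 4 | tert-butyl (2E)-5-[(1R,2R)-2-hydroxy-1-methyl-6-oxocyclohexyl]-2-methylpent-2-enoate | CC(C)(C)OC(=O)/C(C)=C/CC[C@@]1(C)C(=O)CCC[C@H]1O
F2 | step 4 | tert-butyl (1S,4aR,5R,8aR)-5,8a-dihydroxy-1,4a-dimethyldecahydronaphthalene-1-carboxylate | CC(C)(C)OC(=O)[C@@]1(C)CCC[C@]2(C)[C@H](O)CCC[C@]12O
F3 | step 11 | (4S,5R,6R,8R,9S,10S)-8,9-dihydroxy-17-norlabd-13-ene-19,6:15,16-diolide | O=C1OCC(CC[C@@]2(O)[C@H](O)C[C@H]3OC(=O)[C@@]4(C)CCC[C@@]2(C)[C@@H]34)=C1
F4 | step 12 | (4S,5R,6R,9S,10S,13R)-9,13-epoxy-8-oxo-17-norlabdane-19,6:15,16-diolide | O=C1C[C@H]2OC(=O)[C@@]3(C)CCC[C@@](C)([C@@H]23)[C@@]12CC[C@@]1(COC(=O)C1)O2
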